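Amounts first: the flask holds starting material, second substrate and partner at 0.88 M each, and we want to know what stands at 50 min.

| setting | Saturday's | Thursday's | flask |
|---|---|---|---|
| starting material | 0.44 M | 0.66 M | 0.88 M |
| second substrate | 0.88 M | 0.88 M | 0.880 M |
| partner | 0.88 M | 0.88 M | 0.880 M |
| free catalyst | 1.7 mM | 1.7 mM | 1.7 mM |
| remark | run made earlier | run made earlier |  |
| time |  |  | 50 min |

| run | time / min | side product / % | target / % | starting material / % |
|---|---|---|---|---|
| Saturday's | 2.50 | 75.0 | 5.3 | 17.1 |
| Saturday's | 8.00 | 91.4 | 1.5 | 6.3 |
| Saturday's | 15.0 | 95.9 | 2.9 | 4.8 |
| Saturday's | 20.0 | 96.1 | 0.9 | 4.6 |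
| Saturday's | 30.0 | 96.4 | 0 | 3.9 |
| Saturday's | 40.0 | 97.0 | 1.6 | 2.7 |
| Thursday's | 2.50 | 75.1 | 2.1 | 22.7 |
| Thursday's | 8.00 | 87.8 | 0 | 14.2 |
| Thursday's | 15.0 | 87.9 | 0.6 | 10.9 |
| Thursday's | 20.0 | 87.8 | 0 | 11.1 |
| Thursday's | 30.0 | 86.8 | 0.1 | 12.2 |
| Thursday's | 40.0 | 88.6 | 0 | 10.4 |

(each reading ± 1 percentage point)

1. the state of affairs at 50 min: stopped, and by what, or still going (it is still moving / all of the starting material has reacted / the partner has run out first / no working catalyst is left / forward and back rates have come level)
2. side product at 50 min, in percent of the starting material charged
3. amount of target if the flask were left three thousand times as long, in percent of the starting material charged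

- percentages count the starting material that a species holds: one side product counts as two
- the reaction counts as stopped when no species that holds the starting material changes by six tenths of a point or more over the second half of the time

Side product levels off near 96.5% in Saturday's run and near 87.7% in Thursday's, with starting material still present. Two of us read these plateaus differently. The forecast says: “The rate constant falls with time in both runs, so the catalyst is dying.” It gives no working catalyst is left, side product 77% (68% to 83%) and target ever 0.5% (0% to 2%).

I guess otherwise: the partner is the limiting reagent, and two substrates share it. I assume one partner per side product and one per second substrate, which no reading shows. Saturday's side product then took 0.212 M, and the remainder leaves 24.1% of the second substrate. Thursday's run leaves 32.9%.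

Define the sharing exponent s as ln(fraction of starting material left) over ln(fraction of second substrate left). Saturday's run gives 2.36 and Thursday's 1.89, so I carry the mean, 2.12. Rounding it to 2 and closing the partner balance, the flask keeps 41.4% of its second substrate. My side product is therefore 82.8%, above the forecast's number, and I expect the partner to stop the flask.

The flask gives the partner has run out first, with side product 81.0% and target ever 0%.

    partner + catalyst intermediate B → free catalyst + second product (k = 5.20 M⁻¹ s⁻¹)
    starting material + free catalyst ⇌ catalyst intermediate A (K = 2.00 M⁻¹, k = 590 M⁻¹ s⁻¹)
    starting material + target → side product (k = 0.170 M⁻¹ s⁻¹)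
    partner + catalyst intermediate A → free catalyst + target (k = 11.0 M⁻¹ s⁻¹)
    second substrate + free catalyst ⇌ catalyst intermediate B (K = 48.0 M⁻¹, k = 8.20 M⁻¹ s⁻¹)

Partner stands at 0% beside 19% of the starting material and 40% of the second substrate, while catalyst intermediate B, the resting state, holds 92.7% of the catalyst. Side product has moved 5 points at 0.823 M and at 0.942 M of partner. Target's half-life against starting material, 0.077 min, is short beside 50 min. Target stands at 0% then. With 2.12, the flask's second substrate implies 14.5% starting material, against 19%. The neighbour charged 0.53 M of second substrate implies 1.24%, and it holds 4.9%.

The numbers in the tables were computed with made-up constants.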